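Readings and results are simulated with constants of no real substance.

A small charge should favour ring: starting material goes to ring by a first-order step and to open dimer by a second-order one.

| flask | starting material | remark | time |
|---|---|---|---|
| south | 0.013 M | run made earlier |  |
| north-east | 0.055 M | run made earlier |  |
| north | 0.19 M | run made earlier |  |
| ochre | 0.080 M |  | 50 h |
| green | 0.030 M |  | 50 h |
| blue | 0.050 M |  | 50 h |
| teal | 0.015 M |  | 50 h |
| grey | 0.20 M |  | 50 h |

| run | time / h | ring / % | open dimer / % |
|---|---|---|---|
| south | 10.0 | 45.8 | 26.8 |
| south | 20.0 | 59.5 | 28.5 |
| south | 30.0 | 65.5 | 27.3 |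
| south | 40.0 | 69.0 | 28.7 |
| south | 48.0 | 70.5 | 27.6 |
| north-east | 4.00 | 18.2 | 46.2 |
| north-east | 8.00 | 28.5 | 55.0 |
| north-east | 15.0 | 35.0 | 57.6 |
| north-east | 25.0 | 37.8 | 58.7 |
| north-east | 48.0 | 42.1 | 58.6 |
| north | 10.0 | 17.9 | 79.1 |
| north | 20.0 | 19.6 | 79.6 |
| north | 30.0 | 19.6 | 79.9 |
| north | 40.0 | 20.3 | 79.6 |
| north | 48.0 | 18.1 | 78.9 |

(each reading ± 1 percentage point)

- percentages count the starting material that a species holds: one open dimer counts as two
- ring is meant together with its crystals
- solid, in amounts per volume of the solution: crystals
- what may be going on: 2 starting material -> open dimer; starting material -> ring; crystals <-> ring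

- the flasks by share of ring in all that became ring or open dimer, highest first, at 50 h (ochre / green / blue / teal / grey)
- the share of ring in all that became ring or open dimer of the flask you put first, at 50 h
- the share of ring in all that became ring or open dimer of the flask you put last, at 50 h

The first setting is the charge. I divide one rate by the other, so time drops out. The use of starting material by the dimer step over its use by the ring step is [starting material]/K. Following [starting material] down to nothing gives a ring share of ln(1+x)/x, with x the charge over K.

The north-east run ends at 48.0 h with a share of 41.8%. Solving for x gives K = 0.0147 M, the [starting material] at which both steps use it equally fast. It is a selectivity factor with the unit of a concentration. As a check, K gives the south run 71.6%, and its last reading gives 71.9%.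

By hand, teal gets 68.9% and grey 19.7%.

The second setting is time. More time turns remaining starting material into both products, but in the south run hardly any is unaccounted for at 48.0 h. So I expect little from it.

The third is crystals. They count as ring, so they stay inside the share. Falling out only moves ring between its forms, so I add no term for it to the reckoning.

The forecast says teal > green > blue > ochre > grey, with 69% (66% to 72%) on top and 19.5% (17.5% to 21.5%) last: “One K therefore fits all three runs.” My grey lies 0.20 percentage points above its figure.

The simulation gives teal > green > blue > ochre > grey, with teal at 68.2% and grey at 19.3%.

    2 starting material → open dimer (k = 8.00 × 10⁻⁴ /M/s)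
    starting material → ring (k = 2.30 × 10⁻⁵ /s)
    crystals ⇌ ring, rate k3*(cs3 - [ring]) while solid is left; crystals form when [ring] > cs3 (solubility = 2.00 mM, k = 0.00240 /s)

Grey starts with a ratio of 13.6 by my K. At 0.623 h the dimer step in grey still uses starting material 7.8 times as fast as the ring step. For the neighbour of grey charged with 0.050 M, K gives 43.6%, and that flask ends at 42.9%.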